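## Structural features

The target is a monocyclic tetrahydrofuran lignan. With the ring numbered O1, C2, C3, C4, C5, C2 bears a 4-hydroxy-3-methoxyphenyl (guaiacyl) ring, C3 a hydroxymethyl group and C4 a 4-hydroxy-3,5-dimethoxybenzoyl (syringoyl) group; C5 is an unsubstituted CH2. C2, C3 and C4 are three contiguous stereocentres, (2S,3R,4S), with each neighbouring pair trans, the arrangement of lowest strain for this ring. The fragile points are:

- the two free phenols;
- the C2–O1 bond, a benzylic ether para to a phenol and therefore open to acid and to hydrogenolysis;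
- the C4–H bond, α to the ketone and β to O1, so open to epimerisation and elimination;
- the primary hydroxyl and the ketone, which stay open-chain only because they are trans on the ring.

The real difficulty is C2. No enolisation can correct it, so its absolute configuration must come from a reagent, and it must be bonded to C3 next to an electron-rich arene. C3 and C4 are easier, because each can stand next to a carbonyl group at some stage (an ester at C3, the aryl ketone at C4) and be set by equilibration. The key step uses the fact that C2, as a CH2 between O1 and the guaiacyl ring, has hydridic C–H bonds in a 1,5-relation to C3 through C4, C5 and O1. A metal carbene at C3, carrying an ester (the later CH2OH) and a C4 alkene (the later aroyl group), can insert into C2–H and close the ring.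

## Logic of the disconnections

18 ⇒ 17. The two phenolic O–H bonds are traced back to O–benzyl bonds. Benzyl ethers survive base, hydride, palladium coupling and the carbene step, and keep the guaiacyl ring electron-rich. The demand on the forward step is a hydrogenolysis that spares C2–O1 and the ketone.

17 ⇒ 16 ⇒ 15. The C3 hydroxymethyl group is traced back to an ester, which makes C3 enolisable. No hydride reduces an ester beside an aryl ketone, so both carbonyls are reduced (16) and only the benzylic carbinol is re-oxidised. The demand is an oxidant that distinguishes a benzylic from a primary aliphatic hydroxyl.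

15 ⇒ 14. No bond is cut; this is a stereochemical simplification. C3 (α to the ester) and C4 (α to the ketone) are allowed to be of either configuration in 14, because base equilibrates them to the all-trans isomer. The demand is that enolisation does not open the ring by β-elimination of O1.

14 ⇒ 12 (through 13). The ketone C=O is traced back to an exocyclic C4=C alkene, by hydroboration with boron on the benzylic carbon and direct oxidation of C–B to C=O. This makes C4 trigonal, as the carbene step needs. Two demands follow:

- The hydroxy ester must not accumulate. Hydrogen is delivered to C4 anti to the C3 ester, so the new hydroxyl would sit cis to the ester and lactonise.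
- 12 must never see base. Deprotonation at C3 of this β,γ-unsaturated ester would move the alkene into conjugation.

12 ⇒ 11. The strategic cut is C2–C3. In reverse, C3 becomes a diazo carbon and C2 the CH2 of a benzylic ether. The ring, one skeletal bond and two stereocentres disappear, leaving an acyclic ether. The demand is a catalyst that picks one of two enantiotopic hydrogens and a carbene that does nothing but 1,5-insertion.

11 ⇒ 9 + 10. The C3–C4 bond is cut between the diazo carbon and the alkene. A vinyl iodide and a diazoacetate are joined under palladium with retention of alkene geometry. The demand is passed on to 9: iodine must be trans to the aryl group.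

9 ⇒ 7 (through 8). The C–I bond and the vinylic C–H bond are traced back to an alkyne by syn addition of H and Sn, then exchange of Sn for I. The demand is regiocontrol: tin on the alkyne carbon next to the CH2O group.

7 ⇒ 3 + 6. The aryl–alkyne bond is cut (coupling of a terminal alkyne with an aryl iodide). This separates the molecule into its guaiacyl and syringyl halves.

3 ⇒ 1 + 2 and 6 ⇒ 5 ⇒ 4. The O1–C5 ether bond is cut to an alkoxide and a propargylic bromide. The aryl iodide is traced back through O-benzylation and para-iodination to the phenol 4.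

## Other disconnections considered

Alternative 1: The cut goes through O1–C2 and C3–C4. A C4–C5–O1 unit, carbonate A2 (4-[1-(4-benzyloxy-3,5-dimethoxyphenyl)vinyl]-1,3-dioxolan-2-one), would be joined to the C2=C3 bond of benzylidene malonate A3.

- Forward step: a zerovalent palladium catalyst with a chiral ligand would ionise A2 with loss of CO2. The alkoxide end would add to A3 and the malonate carbanion would close on the substituted allyl terminus to give diester A1.
- In its favour: both aryl groups arrive in two short fragments. The 1-arylvinyl group is a ketone masked against hydride, so the ester could be reduced before oxidative cleavage of the alkene and no reduce–reoxidise detour would be needed. Cycloaddition of vinylethylene carbonates with electron-poor alkenes is an established reaction type.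
- Against it here: the ligand would have to control C2 and C4 as well as the allyl regiochemistry. The oxa-Michael addition is reversible, so C2 could erode. One ester must be removed by a hot dealkoxycarbonylation on a β-alkoxy ester, and C3 would be set only by the following protonation.
- Comparison: on step economy and on precedent for the reaction class Alternative 1 is the better plan, and it needs neither a diazo compound nor tin. On stereochemical safety the chosen plan is better, since only one centre (C2) needs catalyst control and no reversible C–O bond formation threatens it. The final equilibration at C4 would be equal in both.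

Alternative 2: The cut goes through O1–C2, C2–C3 and C4–C5. Diol A5 (a 2-aryl-pent-3-ene-1,2-diol with a silyl ether at C5 and the phenol as pivalate) and aldehyde A6 (vanillin pivalate) would be the fragments.

- Forward step: acetal formation, then SnCl4. The oxocarbenium ion at C2 would be attacked by the alkene carbon C3 through a six-membered chair, and migration of C5 to the cationic C4 would contract the ring and turn the tertiary carbinol into the aryl ketone, giving A4.
- In its favour: three bonds, the ring, the ketone at its final oxidation level and all three stereocentres would come from one operation, with only deprotections left.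
- Against it here: A5 must be a single enantiomer at a tertiary benzylic carbinol, which is hard to make and easy to ionise under SnCl4. The alkene of A5 is 1,2-disubstituted and flanked by two allylic oxygens, so it is a poor nucleophile, and the cation at C4 would be secondary. The allylic silyl ether and the acetal could ionise in other ways. C2 and C3 could not be corrected afterwards.
- Comparison: on step economy and redox economy Alternative 2 is clearly better. On mechanism it depends on a cationic cascade with several exits opened by the electron-rich arenes, whereas the chosen plan depends on a single concerted insertion. On stereochemistry it relays one hard-won centre, whereas the chosen plan uses a catalyst for C2 and equilibration for C3 and C4.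

Alternative 3: The cut goes through O1–C2 and C2–C3. Alcohol A8 (a homoallylic alcohol with an allylsilane and a silylated aryl carbinol) and aldehyde A9 (O-benzylvanillin) would be the fragments.

- Forward step: TMSOTf would condense A8 and A9 to an oxocarbenium ion, which the allylsilane would attack through C3, closing the ring and leaving a vinyl group at C3 in A7.
- In its favour: the aldehyde carbon becomes C2 directly, and intramolecular allylsilane additions to oxocarbenium ions are well understood. The vinyl group is a sturdy precursor of CH2OH.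
- Against it here: A8 needs C4 as a single enantiomer plus a carbinol centre that is later destroyed, so its synthesis would take several steps of separate asymmetric chemistry. C2 and C3 would depend on substrate control through a closure that is 5-endo with respect to the oxocarbenium ion. The electron-rich benzylic silyl ether could ionise under TMSOTf. Ozonolysis, desilylation, benzylic oxidation and hydrogenolysis would still follow.
- Comparison: on mechanistic precedent Alternative 3 is better than the chosen plan, and in the simplicity of the C2 fragment it is equal. On stereocontrol it is weaker (one centre made beforehand, two by relay, against one by catalyst and two by equilibration). On step count it is equal at best.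

Key step: step 7

The sense of induction of Rh2(PTTL)4 on this tether is to be found by trial; the enantiomer that leads to 2S is used.

## Route

Step 1
Reactants: 1 4-(benzyloxy)-3-methoxybenzyl alcohol; 2 propargyl bromide
Product: 3 1-(benzyloxy)-2-methoxy-4-[(prop-2-yn-1-yloxy)methyl]benzene
Conditions: NaH, THF–DMF, 0 °C → rt
Reagents that add atoms: none
Why: Williamson ether synthesis; the primary alkoxide displaces bromide from the unhindered propargylic carbon, forming the future O1–C5 bond, and low temperature avoids alkyne–allene isomerisation.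

Step 2
Reactants: 4 2,6-dimethoxyphenol
Product: 5 4-iodo-2,6-dimethoxyphenol
Conditions: N-iodosuccinimide, MeCN, 0 °C, dark
Reagents that add atoms: N-iodosuccinimide, O=C1CCC(=O)N1I
Why: Electrophilic aromatic iodination; the position para to the hydroxyl is the only strongly activated free site, and the mild iodine source at low temperature limits oxidative coupling of the phenol.

Step 3
Reactants: 5 4-iodo-2,6-dimethoxyphenol
Product: 6 2-(benzyloxy)-5-iodo-1,3-dimethoxybenzene
Conditions: BnBr, K2CO3, DMF, rt → 50 °C
Reagents that add atoms: benzyl bromide, BrCc1ccccc1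
Why: O-Alkylation of a phenoxide (Williamson); the flanking methoxy groups slow but do not prevent alkylation.

Step 4
Reactants: 3 1-(benzyloxy)-2-methoxy-4-[(prop-2-yn-1-yloxy)methyl]benzene; 6 2-(benzyloxy)-5-iodo-1,3-dimethoxybenzene
Product: 7 2-(benzyloxy)-5-[3-{[4-(benzyloxy)-3-methoxybenzyl]oxy}prop-1-yn-1-yl]-1,3-dimethoxybenzene
Conditions: PdCl2(PPh3)2 (2 mol %), CuI (4 mol %), Et3N–THF, degassed, rt → 40 °C
Reagents that add atoms: none
Why: Sonogashira coupling of a terminal alkyne with an aryl iodide; the iodide is chosen because the arene is electron-rich, and degassing suppresses alkyne homocoupling.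

Step 5
Reactants: 7 2-(benzyloxy)-5-[3-{[4-(benzyloxy)-3-methoxybenzyl]oxy}prop-1-yn-1-yl]-1,3-dimethoxybenzene
Product: 9 2-(benzyloxy)-5-[(E)-3-{[4-(benzyloxy)-3-methoxybenzyl]oxy}-2-iodoprop-1-en-1-yl]-1,3-dimethoxybenzene, via vinylstannane 8 (not isolated)
Conditions: Bu3SnH, PdCl2(PPh3)2 (3 mol %), THF, 0 °C → rt; then I2, CH2Cl2, 0 °C; aq. KF/Na2S2O3 work-up
Reagents that add atoms: tributyltin hydride (tin in 8), CCCC[SnH](CCCC)CCCC; iodine, II
Why: Palladium-catalysed hydrostannation is a syn addition, and the inductively withdrawing propargylic oxygen and the electron-rich arene on the other alkyne carbon both direct tin to the carbon next to CH2O, so the aryl and CH2O groups end up cis. Iododestannylation proceeds with retention, and any regioisomeric iodide is removed by chromatography.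

Step 6
Reactants: 9 2-(benzyloxy)-5-[(E)-3-{[4-(benzyloxy)-3-methoxybenzyl]oxy}-2-iodoprop-1-en-1-yl]-1,3-dimethoxybenzene; 10 ethyl diazoacetate
Product: 11 ethyl (Z)-4-[4-(benzyloxy)-3,5-dimethoxyphenyl]-3-({[4-(benzyloxy)-3-methoxybenzyl]oxy}methyl)-2-diazobut-3-enoate
Conditions: Pd(PPh3)4 (5 mol %), Et3N, Bu4NBr, MeCN, rt, dark
Reagents that add atoms: none
Why: Palladium-catalysed cross-coupling of a vinyl iodide with a diazoacetate (oxidative addition, base-assisted transfer of the diazoacetate carbon to palladium, reductive elimination) keeps both the diazo group and the alkene geometry, so the carbene carbon ends up trans to the aryl group. 11 is used at once, because vinyldiazoacetates slowly cyclise to pyrazoles.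

Step 7
Reactants: 11 ethyl (Z)-4-[4-(benzyloxy)-3,5-dimethoxyphenyl]-3-({[4-(benzyloxy)-3-methoxybenzyl]oxy}methyl)-2-diazobut-3-enoate
Product: 12 ethyl (2S,3S,Z)-2-[4-(benzyloxy)-3-methoxyphenyl]-4-[4-(benzyloxy)-3,5-dimethoxybenzylidene]tetrahydrofuran-3-carboxylate
Conditions: Rh2(PTTL)4 (1 mol %, enantiomer chosen for the 2S configuration of 12), toluene, 4 Å MS, −40 → 0 °C, slow addition of 11
Reagents that add atoms: none
Why: Proposed new method: the catalyst (a divalent rhodium dimer) expels N2 from 11 to give a rhodium-bound donor/acceptor vinylcarbene at C3, which inserts into one benzylic C2–H bond in a single concerted, asynchronous, hydride-transfer-like event. The closest known reaction type is the enantioselective intramolecular insertion of aryldiazoacetates into benzylic ether C–H bonds that gives 2-aryl-2,3-dihydrobenzofuran-3-carboxylates; here a styryl group replaces the aryl donor and the tether is acyclic. The tetrahydrofuran closes by 1,5 C–H insertion through a five-membered transition state (C3, C4, C5, O1, C2); the C5 hydrogens stand 1,3 to the carbene, the ortho hydrogens of the styryl arene are held away by the alkene geometry, and every other C–H bond is much farther off. C2 is set by the chiral phthalimido-carboxylate ligands, which distinguish the two enantiotopic benzylic hydrogens; this ligand class is chosen because it is the one with precedent for selective insertion into a CH2 group next to oxygen. C3 forms in the same event; the trans isomer is written, the aryl-fused precedent leans towards cis, and either C3 epimer converges in step 9, so nothing depends on it. Site selectivity rests on O1 and the para-alkoxy arene, which make C2–H the most hydridic bond within reach. Chemoselectivity rests on the aryl group being trans to the carbene (no closure onto the arene), on the fully substituted C4 (no 1,2-hydride shift) and on the trisubstituted, aryl-capped alkene (no vinylogous attack, no intermolecular cyclopropanation). Slow addition at low temperature holds back carbene dimerisation and the electrocyclisation of 11 to a pyrazole.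

Step 8
Reactants: 12 ethyl (2S,3S,Z)-2-[4-(benzyloxy)-3-methoxyphenyl]-4-[4-(benzyloxy)-3,5-dimethoxybenzylidene]tetrahydrofuran-3-carboxylate
Product: 14 ethyl (2S,3S)-2-[4-(benzyloxy)-3-methoxyphenyl]-4-[4-(benzyloxy)-3,5-dimethoxybenzoyl]tetrahydrofuran-3-carboxylate as a mixture of C4 epimers, via benzylic borane 13 (not isolated)
Conditions: BH3·SMe2, CH2Cl2, 0 °C → rt; then N-methylmorpholine N-oxide (excess), Pr4N[RuO4] (5 mol %), 4 Å MS, rt
Reagents that add atoms: borane–dimethyl sulfide (boron in 13), [BH3-][S+](C)C; N-methylmorpholine N-oxide, C[N+]1([O-])CCOCC1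
Why: Hydroboration of the trisubstituted alkene places boron on the less substituted, benzylic carbon and hydrogen on C4 (syn addition; the C4 configuration is unimportant here). The amine oxide then converts C–B into C–O and the perruthenate takes the borate to the ketone in the same flask, a known one-pot alkene-to-ketone conversion. The free hydroxy ester, whose hydroxyl would lie cis to the C3 ester and lactonise, is never allowed to accumulate.

Step 9
Reactants: 14 ethyl (2S,3S)-2-[4-(benzyloxy)-3-methoxyphenyl]-4-[4-(benzyloxy)-3,5-dimethoxybenzoyl]tetrahydrofuran-3-carboxylate (C4 epimers)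
Product: 15 ethyl (2S,3S,4S)-2-[4-(benzyloxy)-3-methoxyphenyl]-4-[4-(benzyloxy)-3,5-dimethoxybenzoyl]tetrahydrofuran-3-carboxylate
Conditions: NaOEt (0.3 equiv), EtOH–THF, 0 °C → rt; AcOH quench
Reagents that add atoms: none
Why: Thermodynamic epimerisation through the ketone enolate (C4) and the ester enolate (C3) settles the ring in the all-trans arrangement, while C2 has no acidic hydrogen and keeps its configuration. Ethoxide matches the ester, and ring opening by β-elimination of O1 from either enolate is the reverse of a 5-endo-trig closure and is stereoelectronically slow.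

Step 10
Reactants: 15 ethyl (2S,3S,4S)-2-[4-(benzyloxy)-3-methoxyphenyl]-4-[4-(benzyloxy)-3,5-dimethoxybenzoyl]tetrahydrofuran-3-carboxylate
Product: 16 {(2S,3R,4S)-2-[4-(benzyloxy)-3-methoxyphenyl]-4-[[4-(benzyloxy)-3,5-dimethoxyphenyl](hydroxy)methyl]tetrahydrofuran-3-yl}methanol as a mixture of carbinol epimers
Conditions: LiAlH4, THF, 0 °C; H2O/aq. NaOH work-up
Reagents that add atoms: none
Why: Hydride reduction of ester and ketone together; once both carbonyls are gone C3 and C4 are fixed, and the new carbinol centre is removed in the next step.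

Step 11
Reactants: 16 {(2S,3R,4S)-2-[4-(benzyloxy)-3-methoxyphenyl]-4-[[4-(benzyloxy)-3,5-dimethoxyphenyl](hydroxy)methyl]tetrahydrofuran-3-yl}methanol
Product: 17 [4-(benzyloxy)-3,5-dimethoxyphenyl]{(2S,3R,4S)-2-[4-(benzyloxy)-3-methoxyphenyl]-3-(hydroxymethyl)tetrahydrofuran-4-yl}methanone
Conditions: MnO2 (activated, excess), CH2Cl2, rt
Reagents that add atoms: none
Why: MnO2 oxidises the electron-rich benzylic carbinol and leaves the primary aliphatic hydroxyl untouched. The keto alcohol cannot close to a lactol because CH2OH and aroyl are trans, and the neutral conditions do not disturb C4, which is already in its preferred configuration.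

Step 12
Reactants: 17 [4-(benzyloxy)-3,5-dimethoxyphenyl]{(2S,3R,4S)-2-[4-(benzyloxy)-3-methoxyphenyl]-3-(hydroxymethyl)tetrahydrofuran-4-yl}methanone
Product: 18 (4-hydroxy-3,5-dimethoxyphenyl)[(2S,3R,4S)-2-(4-hydroxy-3-methoxyphenyl)-3-(hydroxymethyl)tetrahydrofuran-4-yl]methanone
Conditions: H2 (1 atm), palladium on carbon (10 wt % Pd), EtOAc, rt, stopped after uptake of two equivalents
Reagents that add atoms: none
Why: Hydrogenolysis of aryl benzyl ethers is much faster than cleavage of the ring C2–O1 bond or reduction of the electron-rich aryl ketone in a neutral, non-protic solvent; no stereocentre is touched.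

## Compound list

1 | 4-(benzyloxy)-3-methoxybenzyl alcohol | COc1cc(CO)ccc1OCc1ccccc1 | starting material
2 | propargyl bromide | C#CCBr | starting material
3 | 1-(benzyloxy)-2-methoxy-4-[(prop-2-yn-1-yloxy)methyl]benzene | COc1cc(COCC#C)ccc1OCc1ccccc1 | intermediate
4 | 2,6-dimethoxyphenol | COc1cccc(OC)c1O | starting material
5 | 4-iodo-2,6-dimethoxyphenol | COc1cc(I)cc(OC)c1O | intermediate
6 | 2-(benzyloxy)-5-iodo-1,3-dimethoxybenzene | COc1cc(I)cc(OC)c1OCc1ccccc1 | intermediate
7 | 2-(benzyloxy)-5-[3-{[4-(benzyloxy)-3-methoxybenzyl]oxy}prop-1-yn-1-yl]-1,3-dimethoxybenzene | COc1cc(COCC#Cc2cc(OC)c(OCc3ccccc3)c(OC)c2)ccc1OCc1ccccc1 | intermediate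
8 | tributyl[(E)-1-[4-(benzyloxy)-3,5-dimethoxyphenyl]-3-{[4-(benzyloxy)-3-methoxybenzyl]oxy}prop-1-en-2-yl]stannane (tin trans to aryl) | CCCC[Sn](CCCC)(CCCC)/C(COCc1ccc(OCc2ccccc2)c(OC)c1)=C/c1cc(OC)c(OCc2ccccc2)c(OC)c1 | intermediate (not isolated)
9 | 2-(benzyloxy)-5-[(E)-3-{[4-(benzyloxy)-3-methoxybenzyl]oxy}-2-iodoprop-1-en-1-yl]-1,3-dimethoxybenzene (iodine trans to aryl) | I/C(COCc1ccc(OCc2ccccc2)c(OC)c1)=C/c1cc(OC)c(OCc2ccccc2)c(OC)c1 | intermediate
10 | ethyl diazoacetate | CCOC(=O)C=[N+]=[N-] | starting material
11 | ethyl (Z)-4-[4-(benzyloxy)-3,5-dimethoxyphenyl]-3-({[4-(benzyloxy)-3-methoxybenzyl]oxy}methyl)-2-diazobut-3-enoate | CCOC(=O)C(=[N+]=[N-])/C(COCc1ccc(OCc2ccccc2)c(OC)c1)=C/c1cc(OC)c(OCc2ccccc2)c(OC)c1 | intermediate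
12 | ethyl (2S,3S,Z)-2-[4-(benzyloxy)-3-methoxyphenyl]-4-[4-(benzyloxy)-3,5-dimethoxybenzylidene]tetrahydrofuran-3-carboxylate | COc1cc([C@H]2OC/C(=C\c3cc(OC)c(OCc4ccccc4)c(OC)c3)[C@@H]2C(=O)OCC)ccc1OCc1ccccc1 | intermediate
13 | ethyl (2S,3S)-2-[4-(benzyloxy)-3-methoxyphenyl]-4-{[4-(benzyloxy)-3,5-dimethoxyphenyl](boranyl)methyl}tetrahydrofuran-3-carboxylate, drawn as the monoalkylborane, mixture at C4 and the boron-bearing carbon | COc1cc([C@H]2OCC(C([BH2])c3cc(OC)c(OCc4ccccc4)c(OC)c3)[C@@H]2C(=O)OCC)ccc1OCc1ccccc1 | intermediate (not isolated)
14 | ethyl (2S,3S)-2-[4-(benzyloxy)-3-methoxyphenyl]-4-[4-(benzyloxy)-3,5-dimethoxybenzoyl]tetrahydrofuran-3-carboxylate, C4 epimers | COc1cc([C@H]2OCC(C(=O)c3cc(OC)c(OCc4ccccc4)c(OC)c3)[C@@H]2C(=O)OCC)ccc1OCc1ccccc1 | intermediate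
15 | ethyl (2S,3S,4S)-2-[4-(benzyloxy)-3-methoxyphenyl]-4-[4-(benzyloxy)-3,5-dimethoxybenzoyl]tetrahydrofuran-3-carboxylate (all-trans) | COc1cc([C@H]2OC[C@@H](C(=O)c3cc(OC)c(OCc4ccccc4)c(OC)c3)[C@@H]2C(=O)OCC)ccc1OCc1ccccc1 | intermediate
16 | {(2S,3R,4S)-2-[4-(benzyloxy)-3-methoxyphenyl]-4-[[4-(benzyloxy)-3,5-dimethoxyphenyl](hydroxy)methyl]tetrahydrofuran-3-yl}methanol, carbinol epimers | COc1cc([C@H]2OC[C@@H](C(O)c3cc(OC)c(OCc4ccccc4)c(OC)c3)[C@@H]2CO)ccc1OCc1ccccc1 | intermediate
17 | [4-(benzyloxy)-3,5-dimethoxyphenyl]{(2S,3R,4S)-2-[4-(benzyloxy)-3-methoxyphenyl]-3-(hydroxymethyl)tetrahydrofuran-4-yl}methanone | COc1cc([C@H]2OC[C@@H](C(=O)c3cc(OC)c(OCc4ccccc4)c(OC)c3)[C@@H]2CO)ccc1OCc1ccccc1 | intermediate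
18 | (4-hydroxy-3,5-dimethoxyphenyl)[(2S,3R,4S)-2-(4-hydroxy-3-methoxyphenyl)-3-(hydroxymethyl)tetrahydrofuran-4-yl]methanone (ring numbered O1, C2 guaiacyl, C3, C4, C5) | COc1cc([C@H]2OC[C@@H](C(=O)c3cc(OC)c(O)c(OC)c3)[C@@H]2CO)ccc1O | target

## Step count and least certain steps

Total step count: 12. Longest linear sequence: 11 steps (steps 2 to 12, from 4).

Step 7 (key step, proposed new method). Two things are most likely to go wrong. The carbene may be diverted before it reaches C2–H: closure of the vinylcarbene to a cyclopropene, attack on the electron-rich guaiacyl ring, or dimerisation. Or the discrimination between the two benzylic hydrogens may be poor, because the acyclic tether is less ordered than the aryl-fused case on which the catalyst choice rests.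

The fallback uses a known palladium-mediated three-component cascade. It sets out from 6 and comes back at 12.
- Knoevenagel condensation of commercial aldehyde A9 with diethyl malonate gives diethyl 2-[4-(benzyloxy)-3-methoxybenzylidene]malonate F1.
- Propargyl alcohol with t-BuOK, F1 and 6 under PdCl2(PPh3)2 (reduced in the flask to zerovalent palladium) in DMSO–THF give diethyl (Z)-2-[4-(benzyloxy)-3-methoxyphenyl]-4-[4-(benzyloxy)-3,5-dimethoxybenzylidene]dihydrofuran-3,3(2H)-dicarboxylate F2. The alkoxide adds to F1 (O1–C2), the malonate anion attacks the alkyne anti to the arylpalladium species (C3–C4), and the aryl group ends up trans to C3.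
- Krapcho dealkoxycarbonylation (LiCl, wet DMSO, heat) gives racemic ethyl (Z)-trans-2-[4-(benzyloxy)-3-methoxyphenyl]-4-[4-(benzyloxy)-3,5-dimethoxybenzylidene]tetrahydrofuran-3-carboxylate F3.
- Preparative chromatography on a chiral stationary phase gives 12; its (2R,3R) enantiomer F4 is set aside.

Step 6. Oxidative addition and coupling at the hindered, electron-rich, α-branched vinyl iodide may be slow, and during a long reaction the product can be lost through palladium-carbene formation or cyclisation to a pyrazole. The fallback sets out from 9 and comes back at 11. Negishi-type coupling of 9 with the Reformatsky reagent BrZnCH2CO2Et (Pd(dba)2, P(t-Bu)3, THF, rt) gives ethyl (Z)-4-[4-(benzyloxy)-3,5-dimethoxyphenyl]-3-({[4-(benzyloxy)-3-methoxybenzyl]oxy}methyl)but-3-enoate F5. Diazo transfer to this β,γ-unsaturated ester with 4-acetamidobenzenesulfonyl azide and DBU in MeCN at 0 °C gives 11.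

Step 8. Borane may attack the C3 ester, hydroboration of the hindered alkene may stall, or a transient cis hydroxy ester may lactonise before it is oxidised. The fallback removes the ester first. It sets out from 12 and comes back at 17.
- LiAlH4 reduction of 12 gives {(2S,3R,Z)-2-[4-(benzyloxy)-3-methoxyphenyl]-4-[4-(benzyloxy)-3,5-dimethoxybenzylidene]tetrahydrofuran-3-yl}methanol F6.
- Hydroboration–oxidation (BH3·THF; then NaOH, H2O2) gives the diol {(2S,3R)-2-[4-(benzyloxy)-3-methoxyphenyl]-4-[[4-(benzyloxy)-3,5-dimethoxyphenyl](hydroxy)methyl]tetrahydrofuran-3-yl}methanol F7, as a mixture at C4 and the carbinol carbon.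
- Dess–Martin oxidation of both hydroxyls, then equilibration with Et3N, gives the all-trans keto aldehyde (2S,3S,4S)-2-[4-(benzyloxy)-3-methoxyphenyl]-4-[4-(benzyloxy)-3,5-dimethoxybenzoyl]tetrahydrofuran-3-carbaldehyde F8.
- NaBH4 at −78 °C reduces only the aldehyde and gives 17.

Step 12. Over-reduction is the risk: once the para phenol is free the C2–O1 bond becomes more prone to hydrogenolysis, and the aryl ketone can be reduced on long exposure. The fallback replaces hydrogenation by Lewis-acid debenzylation with a cation scavenger (BCl3, pentamethylbenzene, CH2Cl2, −78 °C). It sets out from 17 and comes back at 18, and makes no new compound.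

## Further compounds

F1 | step 7 | diethyl 2-[4-(benzyloxy)-3-methoxybenzylidene]malonate | CCOC(=O)C(=Cc1ccc(OCc2ccccc2)c(OC)c1)C(=O)OCC
F2 | step 7 | diethyl (Z)-2-[4-(benzyloxy)-3-methoxyphenyl]-4-[4-(benzyloxy)-3,5-dimethoxybenzylidene]dihydrofuran-3,3(2H)-dicarboxylate (racemic) | CCOC(=O)C1(C(=O)OCC)C(c2ccc(OCc3ccccc3)c(OC)c2)OC/C1=C\c1cc(OC)c(OCc2ccccc2)c(OC)c1
F3 | step 7 | racemic ethyl (Z)-trans-2-[4-(benzyloxy)-3-methoxyphenyl]-4-[4-(benzyloxy)-3,5-dimethoxybenzylidene]tetrahydrofuran-3-carboxylate | CCOC(=O)C1C(c2ccc(OCc3ccccc3)c(OC)c2)OC/C1=C\c1cc(OC)c(OCc2ccccc2)c(OC)c1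
F4 | step 7 | ethyl (2R,3R,Z)-2-[4-(benzyloxy)-3-methoxyphenyl]-4-[4-(benzyloxy)-3,5-dimethoxybenzylidene]tetrahydrofuran-3-carboxylate (enantiomer of 12) | COc1cc([C@@H]2OC/C(=C\c3cc(OC)c(OCc4ccccc4)c(OC)c3)[C@H]2C(=O)OCC)ccc1OCc1ccccc1
F5 | step 6 | ethyl (Z)-4-[4-(benzyloxy)-3,5-dimethoxyphenyl]-3-({[4-(benzyloxy)-3-methoxybenzyl]oxy}methyl)but-3-enoate | CCOC(=O)C/C(COCc1ccc(OCc2ccccc2)c(OC)c1)=C/c1cc(OC)c(OCc2ccccc2)c(OC)c1
F6 | step 8 | {(2S,3R,Z)-2-[4-(benzyloxy)-3-methoxyphenyl]-4-[4-(benzyloxy)-3,5-dimethoxybenzylidene]tetrahydrofuran-3-yl}methanol | COc1cc([C@H]2OC/C(=C\c3cc(OC)c(OCc4ccccc4)c(OC)c3)[C@@H]2CO)ccc1OCc1ccccc1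
F7 | step 8 | {(2S,3R)-2-[4-(benzyloxy)-3-methoxyphenyl]-4-[[4-(benzyloxy)-3,5-dimethoxyphenyl](hydroxy)methyl]tetrahydrofuran-3-yl}methanol, mixture at C4 and the carbinol carbon | COc1cc([C@H]2OCC(C(O)c3cc(OC)c(OCc4ccccc4)c(OC)c3)[C@@H]2CO)ccc1OCc1ccccc1
F8 | step 8 | (2S,3S,4S)-2-[4-(benzyloxy)-3-methoxyphenyl]-4-[4-(benzyloxy)-3,5-dimethoxybenzoyl]tetrahydrofuran-3-carbaldehyde | COc1cc([C@H]2OC[C@@H](C(=O)c3cc(OC)c(OCc4ccccc4)c(OC)c3)[C@@H]2C=O)ccc1OCc1ccccc1
F0 | step 12 | none | none
A1 | alternative 1 | dimethyl 2,4-cis-2-[4-(benzyloxy)-3-methoxyphenyl]-4-{1-[4-(benzyloxy)-3,5-dimethoxyphenyl]vinyl}dihydrofuran-3,3(2H)-dicarboxylate | COc1cc([C@H]2OC[C@@H](C(=C)c3cc(OC)c(OCc4ccccc4)c(OC)c3)C2(C(=O)OC)C(=O)OC)ccc1OCc1ccccc1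
A2 | alternative 1 | 4-{1-[4-(benzyloxy)-3,5-dimethoxyphenyl]vinyl}-1,3-dioxolan-2-one | C=C(c1cc(OC)c(OCc2ccccc2)c(OC)c1)C1COC(=O)O1
A3 | alternative 1 | dimethyl 2-[4-(benzyloxy)-3-methoxybenzylidene]malonate | COC(=O)C(=Cc1ccc(OCc2ccccc2)c(OC)c1)C(=O)OC
A4 | alternative 2 | all-trans 2-aryl-3-[(tert-butyldiphenylsilyloxy)methyl]-4-aroyl tetrahydrofuran with both phenols as pivalates (ring configuration as in 18) | COc1cc([C@H]2OC[C@@H](C(=O)c3cc(OC)c(OC(=O)C(C)(C)C)c(OC)c3)[C@@H]2CO[Si](c2ccccc2)(c2ccccc2)C(C)(C)C)ccc1OC(=O)C(C)(C)C
A5 | alternative 2 | 4-[(E)-5-(tert-butyldiphenylsilyloxy)-1,2-dihydroxypent-3-en-2-yl]-2,6-dimethoxyphenyl pivalate, one enantiomer at the carbinol carbon (descriptor left open) | COc1cc(C(O)(CO)/C=C/CO[Si](c2ccccc2)(c2ccccc2)C(C)(C)C)cc(OC)c1OC(=O)C(C)(C)C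
A6 | alternative 2 | 4-formyl-2-methoxyphenyl pivalate | COc1cc(C=O)ccc1OC(=O)C(C)(C)C
A7 | alternative 3 | 2-[4-(benzyloxy)-3-methoxyphenyl]-3-vinyl-4-{[4-(benzyloxy)-3,5-dimethoxyphenyl](tert-butyldimethylsilyloxy)methyl}tetrahydrofuran (ring configuration as in 18) | COc1cc([C@H]2OC[C@@H]([C@@H](O[Si](C)(C)C(C)(C)C)c3cc(OC)c(OCc4ccccc4)c(OC)c3)[C@@H]2C=C)ccc1OCc1ccccc1
A8 | alternative 3 | (E)-2-{[4-(benzyloxy)-3,5-dimethoxyphenyl](tert-butyldimethylsilyloxy)methyl}-5-(trimethylsilyl)pent-3-en-1-ol, configured as in A7 | OC[C@@H]([C@@H](O[Si](C)(C)C(C)(C)C)c1cc(OC)c(OCc2ccccc2)c(OC)c1)/C=C/C[Si](C)(C)C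
A9 | alternative 3 | 4-(benzyloxy)-3-methoxybenzaldehyde (O-benzylvanillin) | COc1cc(C=O)ccc1OCc1ccccc1
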